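**Strategy.** Ring A is disconnected across C1–C2 and C3–C4. Its substituents (C1 CO2Me, C6 O-aryl, C5 H, C4 CH3) match C3 to C6 of a 3-carbomethoxy-4-aryloxy-6-methyl-2-pyrone, so only C2 with its oxygen and C3 are missing. One thermal operation supplies them. Inverse-demand [4+2] addition of 1,1-bis(trimethylsilyloxy)ethene, then loss of CO2 and Me3SiOH, gives the salicylate with the hindered diaryl ether already in place. That ether is made earlier by addition–elimination of the ring B phenoxide at pyrone C4. The precursor carries ring B with C2' O-MOM and C6' CH2OTBS, and the acetate is installed last.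

Key step: step 10

Remark on the design:
- The ring B nucleophile cannot carry the acetate. A phenoxide ortho to CH2OAc and para to OCH3 expels acetate and forms an ortho-quinone methide.
- A free CH2OH next to the aryloxypyrone would capture pyrone C4 by a Smiles-type O-to-O shift through a six-membered spiro adduct.
- The benzylic oxygen is therefore kept as a TBS ether until ring A is aromatic.

Remark on ring B: in the bromo aldehyde starting material the methoxy group sits at the future C2' and bromine at the future C4'. The bromide is therefore exchanged for OCH3 and the original methyl ether is cleaved.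

Remark on numbering: salts formed by simple deprotonation (enolates, phenoxides) are not numbered. The target has no stereocentre.

**Route**

Step 1
Reactants: 1 dimethyl malonate; 2 2,2,6-trimethyl-4H-1,3-dioxin-4-one
Product: 5 methyl 4-hydroxy-6-methyl-2-oxo-2H-pyran-3-carboxylate, via acetylketene 3 (not isolated), via dimethyl acetoacetylmalonate 4 (not isolated)
Conditions: NaH (1.05 equiv), 1,4-dioxane, rt; 2, 100 °C, acetone distilled off; 1 M HCl
Reagents that add atoms: none
Why: Retro-hetero-Diels–Alder cleavage of the diketene–acetone adduct releases acetylketene, which C-acylates the sodium malonate (acetoacetylation), and the enol oxygen of the δ-ketone then lactonises onto one ester with loss of methanol, which is the established malonate route to 3-alkoxycarbonyl-4-hydroxy-2-pyrones.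

Step 2
Reactants: 5 methyl 4-hydroxy-6-methyl-2-oxo-2H-pyran-3-carboxylate
Product: 6 methyl 6-methyl-4-(4-methylphenylsulfonyloxy)-2-oxo-2H-pyran-3-carboxylate
Conditions: TsCl, iPr2NEt, CH2Cl2, 0 °C; short silica filtration
Reagents that add atoms: p-toluenesulfonyl chloride, Cc1ccc(cc1)S(=O)(=O)Cl
Why: O-sulfonylation of the acidic vinylogous-acid OH at C4, as practised on 4-hydroxy-6-methyl-2-pyrone, should turn C4 into an acceptor carbon that bears a leaving group, and the hindered amine cannot add to the ring.

Step 3
Reactants: 7 5-bromo-2-hydroxy-3-methoxybenzaldehyde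
Product: 8 2-hydroxy-3,5-dimethoxybenzaldehyde
Conditions: NaOMe (5 equiv), CuBr (10 mol %), DMF–MeOH, 110 °C; aq. HCl
Reagents that add atoms: sodium methoxide, [Na+].[O-]C
Why: Ullmann-type copper-catalysed methoxylation of an aryl bromide, well established on bromo-hydroxybenzaldehydes such as 5-bromovanillin, places OCH3 at the future C4' while the phenoxide keeps the aldehyde out of Cannizzaro chemistry.

Step 4
Reactants: 8 2-hydroxy-3,5-dimethoxybenzaldehyde
Product: 9 2,3-dihydroxy-5-methoxybenzaldehyde
Conditions: AlCl3 (1.2 equiv), pyridine (4.5 equiv), CH2Cl2, reflux; 2 M HCl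
Reagents that add atoms: none
Why: In this neighbouring-group-assisted aryl methyl ether cleavage the aluminium phenoxide chelates and activates only the adjacent C3 methoxy group, so the isolated C5 methoxy group should survive.

Step 5
Reactants: 9 2,3-dihydroxy-5-methoxybenzaldehyde
Product: 10 2-hydroxy-5-methoxy-3-(methoxymethoxy)benzaldehyde
Conditions: NaH (2.2 equiv), DMF, 0 °C; MOMCl (1.0 equiv), 0 °C; aq. NH4Cl
Reagents that add atoms: chloromethyl methyl ether, COCCl
Why: In this Williamson-type alkylation of the catechol dianion the O3 phenoxide is not delocalised into the aldehyde and is the more nucleophilic site, so it takes the single equivalent of MOMCl and leaves the chelated O2–H (the future ether oxygen) free.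

Step 6
Reactants: 10 2-hydroxy-5-methoxy-3-(methoxymethoxy)benzaldehyde
Product: 11 2-(hydroxymethyl)-4-methoxy-6-(methoxymethoxy)phenol
Conditions: NaBH4, THF–MeOH, 0 °C; aq. NH4Cl
Reagents that add atoms: none
Why: Borohydride reduction of an aromatic aldehyde leaves the MOM and methyl ethers untouched, and the cold, near-neutral work-up avoids ionisation of the salicyl alcohol.

Step 7
Reactants: 11 2-(hydroxymethyl)-4-methoxy-6-(methoxymethoxy)phenol
Product: 12 2-(tert-butyldimethylsilyloxymethyl)-4-methoxy-6-(methoxymethoxy)phenol
Conditions: TBSCl (1.05 equiv), imidazole, CH2Cl2, 0 °C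
Reagents that add atoms: tert-butyldimethylsilyl chloride, CC(C)(C)[Si](C)(C)Cl
Why: Chemoselective silylation is expected because the primary alcohol reacts faster than the doubly ortho-flanked phenol, and any aryl silyl ether formed would pass silicon on to the alcohol, as is known for salicyl alcohol.

Step 8
Reactants: 13 trimethylsilyl acetate
Product: 14 1,1-bis(trimethylsilyloxy)ethene
Conditions: LiN(iPr)2, THF, −78 °C; Me3SiCl, −78 °C to rt; distillation
Reagents that add atoms: chlorotrimethylsilane, C[Si](C)(C)Cl
Why: Kinetic deprotonation of the silyl ester and O-silylation of its lithium enolate is the standard preparation of ketene bis(silyl) acetals, and distillation removes any C-silylated isomer.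

Step 9
Reactants: 12 2-(tert-butyldimethylsilyloxymethyl)-4-methoxy-6-(methoxymethoxy)phenol; 6 methyl 6-methyl-4-(4-methylphenylsulfonyloxy)-2-oxo-2H-pyran-3-carboxylate
Product: 15 methyl 4-[2-(tert-butyldimethylsilyloxymethyl)-4-methoxy-6-(methoxymethoxy)phenoxy]-6-methyl-2-oxo-2H-pyran-3-carboxylate
Conditions: 12, NaH (1.0 equiv), THF, 0 °C; then 6, 0 °C to rt
Reagents that add atoms: none
Why: Addition–elimination (vinylogous acyl substitution) of a phenoxide at C4 is known for 4-sulfonyloxy-2-pyrones and -coumarins and is made easier here by the C3 ester, and the ortho silyl ether, unlike an acetate, is not expelled by the phenoxide.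

Step 10
Reactants: 15 methyl 4-[2-(tert-butyldimethylsilyloxymethyl)-4-methoxy-6-(methoxymethoxy)phenoxy]-6-methyl-2-oxo-2H-pyran-3-carboxylate; 14 1,1-bis(trimethylsilyloxy)ethene
Product: 19 methyl 2-[2-(tert-butyldimethylsilyloxymethyl)-4-methoxy-6-(methoxymethoxy)phenoxy]-6-hydroxy-4-methylbenzoate, via bridged lactone 16 (not isolated), via bis(trimethylsilyloxy)cyclohexadiene 17 (not isolated), via aryl trimethylsilyl ether 18 (not isolated)
Conditions: 14 (5 equiv), toluene, 110–130 °C, sealed tube, argon; then THF–aq. citric acid, rt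
Reagents that add atoms: none
Why: In this inverse-electron-demand Diels–Alder reaction the diene C3=C4–C5=C6 of 15, lowered in energy by the lactone carbonyl and the C3 ester, adds the electron-rich alkene of 14 in an asynchronous [4+2] event in which CH2 bonds to pyrone C6 and the dioxygenated carbon to pyrone C3, giving racemic bridged lactone 16. Retro-[4+2] loss of CO2 gives diene 17, 1,2-elimination of Me3SiOH across ring A C2–C3 aromatises it to 18, and the buffered aqueous work-up cleaves the labile aryl silyl ether to the chelated phenol 19. The closest known reaction type is the conversion of 3-carbomethoxy-2-pyrones into 2-alkoxybenzoates with 1,1-dialkoxyethenes. Ring A closes as a six-membered carbocycle by intermolecular cycloaddition that makes both new bonds (C1–C2 and C3–C4) in one event, and the two bridgehead stereocentres of 16 vanish on aromatisation, so no stereocontrol is needed. Regiochemistry follows from pairing the nucleophilic CH2 with the δ-carbon C6 of the doubly activated dienoate, while addition–elimination at C4 is held back by the donor oxygen on that carbon, by the two ortho substituents of ring B that shield it, and by the non-polar medium, which disfavours a free zwitterion. The TBS ether, MOM ether and methyl ester are inert to neutral thermolysis, and the excess of 14 makes up for dienophile lost to the protic by-product.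

Step 11
Reactants: 19 methyl 2-[2-(tert-butyldimethylsilyloxymethyl)-4-methoxy-6-(methoxymethoxy)phenoxy]-6-hydroxy-4-methylbenzoate
Product: 20 methyl 2-hydroxy-6-[2-hydroxy-6-(hydroxymethyl)-4-methoxyphenoxy]-4-methylbenzoate
Conditions: HCl (1.25 M in MeOH), 40 °C
Reagents that add atoms: none
Why: Acid-catalysed methanolysis should remove the phenolic MOM acetal and the primary TBS ether together, ester exchange is degenerate in methanol, and the benzylic alcohol has only one weak ortho donor and should not ionise.

Step 12
Reactants: 20 methyl 2-hydroxy-6-[2-hydroxy-6-(hydroxymethyl)-4-methoxyphenoxy]-4-methylbenzoate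
Product: 21 betaethrin A, methyl 2-[2-(acetoxymethyl)-6-hydroxy-4-methoxyphenoxy]-6-hydroxy-4-methylbenzoate
Conditions: AcOH (1.5 equiv), PPh3, DIAD (1.3 equiv each), THF, 0 °C
Reagents that add atoms: acetic acid, CC(=O)O
Why: In this Mitsunobu esterification only the aliphatic alcohol is activated as an alkoxyphosphonium ion and only acetic acid, far more acidic than either phenol, is deprotonated to act as nucleophile, so both phenols should stay free under base-free conditions that also avoid lactonisation onto the ring A ester.

**Compound list**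

1 | dimethyl malonate | COC(=O)CC(=O)OC | starting material
2 | 2,2,6-trimethyl-4H-1,3-dioxin-4-one | CC1=CC(=O)OC(C)(C)O1 | starting material
3 | acetylketene | CC(=O)C=C=O | intermediate
4 | dimethyl 2-(3-oxobutanoyl)propanedioate | CC(=O)CC(=O)C(C(=O)OC)C(=O)OC | intermediate
5 | methyl 4-hydroxy-6-methyl-2-oxo-2H-pyran-3-carboxylate | COC(=O)C1=C(O)C=C(C)OC1=O | intermediate
6 | methyl 6-methyl-4-(4-methylphenylsulfonyloxy)-2-oxo-2H-pyran-3-carboxylate | COC(=O)C1=C(OS(=O)(=O)c2ccc(C)cc2)C=C(C)OC1=O | intermediate
7 | 5-bromo-2-hydroxy-3-methoxybenzaldehyde | COc1cc(Br)cc(C=O)c1O | starting material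
8 | 2-hydroxy-3,5-dimethoxybenzaldehyde | COc1cc(OC)c(O)c(C=O)c1 | intermediate
9 | 2,3-dihydroxy-5-methoxybenzaldehyde | COc1cc(O)c(O)c(C=O)c1 | intermediate
10 | 2-hydroxy-5-methoxy-3-(methoxymethoxy)benzaldehyde | COCOc1cc(OC)cc(C=O)c1O | intermediate
11 | 2-(hydroxymethyl)-4-methoxy-6-(methoxymethoxy)phenol | COCOc1cc(OC)cc(CO)c1O | intermediate
12 | 2-(tert-butyldimethylsilyloxymethyl)-4-methoxy-6-(methoxymethoxy)phenol | COCOc1cc(OC)cc(CO[Si](C)(C)C(C)(C)C)c1O | intermediate
13 | trimethylsilyl acetate | CC(=O)O[Si](C)(C)C | starting material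
14 | 1,1-bis(trimethylsilyloxy)ethene | C=C(O[Si](C)(C)C)O[Si](C)(C)C | intermediate
15 | methyl 4-[2-(tert-butyldimethylsilyloxymethyl)-4-methoxy-6-(methoxymethoxy)phenoxy]-6-methyl-2-oxo-2H-pyran-3-carboxylate | COC(=O)C1=C(Oc2c(CO[Si](C)(C)C(C)(C)C)cc(OC)cc2OCOC)C=C(C)OC1=O | intermediate
16 | methyl 5-aryloxy-1-methyl-3-oxo-8,8-bis(trimethylsilyloxy)-2-oxabicyclo[2.2.2]oct-5-ene-4-carboxylate (aryl = ring B of 15; racemic, bridgeheads fixed by the bicycle) | COC(=O)C12C(=O)OC(C)(C=C1Oc3c(CO[Si](C)(C)C(C)(C)C)cc(OC)cc3OCOC)CC2(O[Si](C)(C)C)O[Si](C)(C)C | intermediate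
17 | methyl 2-aryloxy-4-methyl-6,6-bis(trimethylsilyloxy)cyclohexa-1,3-diene-1-carboxylate (aryl = ring B of 15) | COC(=O)C1=C(Oc2c(CO[Si](C)(C)C(C)(C)C)cc(OC)cc2OCOC)C=C(C)CC1(O[Si](C)(C)C)O[Si](C)(C)C | intermediate
18 | methyl 2-[2-(tert-butyldimethylsilyloxymethyl)-4-methoxy-6-(methoxymethoxy)phenoxy]-4-methyl-6-(trimethylsilyloxy)benzoate | COC(=O)c1c(O[Si](C)(C)C)cc(C)cc1Oc1c(CO[Si](C)(C)C(C)(C)C)cc(OC)cc1OCOC | intermediate
19 | methyl 2-[2-(tert-butyldimethylsilyloxymethyl)-4-methoxy-6-(methoxymethoxy)phenoxy]-6-hydroxy-4-methylbenzoate | COC(=O)c1c(O)cc(C)cc1Oc1c(CO[Si](C)(C)C(C)(C)C)cc(OC)cc1OCOC | intermediate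
20 | methyl 2-hydroxy-6-[2-hydroxy-6-(hydroxymethyl)-4-methoxyphenoxy]-4-methylbenzoate | COC(=O)c1c(O)cc(C)cc1Oc1c(CO)cc(OC)cc1O | intermediate
21 | betaethrin A | COC(=O)c1c(O)cc(C)cc1Oc1c(O)cc(OC)cc1COC(C)=O | target

**Step count.** Total: 12 steps. Longest linear sequence: 9 steps (steps 3, 4, 5, 6, 7, 9, 10, 11, 12, from 7).

**Steps most likely to fail**

1. Step 10.
   - The aryloxy donor at pyrone C4 may slow the cycloaddition. Thermal O-to-C silyl shift and protonolysis could then use up the ketene acetal first, or conjugate addition at C4 with expulsion of the ring B phenoxide could take over.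
   - The fallback sets out from 12 and comes back at 20. Ring A is bought ready-made and the ether is formed by cross-coupling.
   - Commercial methyl 2,6-dihydroxy-4-methylbenzoate F1 is mono-protected (MOMCl 1 equiv, iPr2NEt, CH2Cl2) to methyl 2-hydroxy-6-(methoxymethoxy)-4-methylbenzoate F2.
   - The remaining chelated phenol is converted (Tf2O, pyridine, 0 °C) into methyl 2-(methoxymethoxy)-4-methyl-6-(trifluoromethylsulfonyloxy)benzoate F3.
   - Buchwald–Hartwig-type C–O coupling of F3 with 12 (Pd(OAc)2, t-BuXPhos, K3PO4, toluene, 100 °C) should give methyl 2-[2-(tert-butyldimethylsilyloxymethyl)-4-methoxy-6-(methoxymethoxy)phenoxy]-6-(methoxymethoxy)-4-methylbenzoate F4.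
   - The conditions of step 11 then remove both MOM groups and the silyl group and give 20.

2. Step 9.
   - The doubly ortho-substituted phenoxide may attack sulfur of the tosylate (sulfonyl transfer) or merely deprotonate the C6 methyl group, so that substitution at C4 stalls.
   - The fallback sets out from 5 and comes back at 15. The sulfonate is replaced by a smaller leaving group that offers no second electrophilic centre.
   - Treatment of 5 with POCl3 (neat, 80 °C) should give the vinylogous acid chloride methyl 4-chloro-6-methyl-2-oxo-2H-pyran-3-carboxylate F5.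
   - F5 is then treated with the sodium salt of 12 (NaH, THF, 0 °C) to give 15.

3. Step 12.
   - O-alkylation of a phenol by the activated benzylic position, or sluggish activation of the hindered alcohol, would erode the chemoselectivity.
   - The fallback sets out from 19 and comes back at 21. Deprotection is staged so that only the chelated ring A phenol is free when the acetate is introduced.
   - Bu4NF buffered with AcOH (THF, 0 °C) should give methyl 2-hydroxy-6-[2-(hydroxymethyl)-4-methoxy-6-(methoxymethoxy)phenoxy]-4-methylbenzoate F6.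
   - Ac2O (1.1 equiv) and pyridine in CH2Cl2 at 0 °C acetylate the primary alcohol ahead of the hydrogen-bonded phenol, giving methyl 2-[2-(acetoxymethyl)-4-methoxy-6-(methoxymethoxy)phenoxy]-6-hydroxy-4-methylbenzoate F7.
   - CF3CO2H in CH2Cl2 at 0 °C, an alcohol-free medium that spares the acetate, removes the MOM group to give 21.

**Further compounds**

F1 | step 10 | methyl 2,6-dihydroxy-4-methylbenzoate (bought) | COC(=O)c1c(O)cc(C)cc1O
F2 | step 10 | methyl 2-hydroxy-6-(methoxymethoxy)-4-methylbenzoate | COC(=O)c1c(O)cc(C)cc1OCOC
F3 | step 10 | methyl 2-(methoxymethoxy)-4-methyl-6-(trifluoromethylsulfonyloxy)benzoate | COC(=O)c1c(OCOC)cc(C)cc1OS(=O)(=O)C(F)(F)F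
F4 | step 10 | methyl 2-[2-(tert-butyldimethylsilyloxymethyl)-4-methoxy-6-(methoxymethoxy)phenoxy]-6-(methoxymethoxy)-4-methylbenzoate | COC(=O)c1c(OCOC)cc(C)cc1Oc1c(CO[Si](C)(C)C(C)(C)C)cc(OC)cc1OCOC
F5 | step 9 | methyl 4-chloro-6-methyl-2-oxo-2H-pyran-3-carboxylate | COC(=O)C1=C(Cl)C=C(C)OC1=O
F6 | step 12 | methyl 2-hydroxy-6-[2-(hydroxymethyl)-4-methoxy-6-(methoxymethoxy)phenoxy]-4-methylbenzoate | COC(=O)c1c(O)cc(C)cc1Oc1c(CO)cc(OC)cc1OCOC
F7 | step 12 | methyl 2-[2-(acetoxymethyl)-4-methoxy-6-(methoxymethoxy)phenoxy]-6-hydroxy-4-methylbenzoate | COC(=O)c1c(O)cc(C)cc1Oc1c(COC(C)=O)cc(OC)cc1OCOC
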